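## Analysis of the target

Caraganin C is a 3,4-dihydro-2H-chromene (chroman). Its benzo ring (ring A) carries one methoxy group at C7, and the pyran ring carries three contiguous substituents: a 2,4-dimethoxyphenyl group at C2, a 4-hydroxybenzyl group at C3 and an (E)-2-(4-hydroxyphenyl)ethenyl group at C4. The SMILES of the target is read as (2R,3R,4R). The substituents are 2,3-trans and 3,4-trans, so all three can be equatorial on the half-chair, which makes this the thermodynamically preferred diastereomer. The sensitive sites are the two free phenols (one conjugated with the styrene double bond), the C2–O1 bond (a benzylic ether of an aryl ring with ortho and para methoxy groups, which ionises readily under acid) and the C4–H bond, which is both benzylic and allylic. The synthesis is hard for three reasons: three adjacent stereocentres and an E-alkene must be set with absolute control, five phenolic oxygens (three methylated, two free) must be told apart, and O1 sits meta to the only other oxygen of ring A, so it cannot be introduced by electrophilic substitution of a simple phenol. The strategy rests on exactly this pattern: C7 is para to C4a and C8a is ortho to C4a. A 4-substituted phenol whose hydroxyl is the future C7 oxygen therefore becomes, after oxidation to a cyclohexa-2,5-dienone, an acceptor whose β-carbon is the future C8a. Chroman numbering (O1, C2, C3, C4, C4a, C5 to C8, C8a) is used for these atoms in all intermediates, open-chain ones included.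

## Retrosynthetic reasoning

**25 ⇒ 24 ⇒ 23.** The two allyl–oxygen bonds and the C7 O–methyl bond are cut last. In 23 the C7 hydroxyl is the only free phenol, so its methylation needs no selectivity. The two phenols that must end up free stay as allyl ethers, which survive base, hydride, organolithium, oxidant and acid, and are removed at the end under neutral conditions that spare the acid-labile C2–O1 bond and the styrene.

**23 ⇒ 21 (through 22).** The O1–C8a bond is cut. Cutting O1–C2 or C4–C4a instead would force the stereotriad to be created during ring closure. Cutting O1–C8a leaves C2, C3 and C4 untouched and turns an aryl ether bond that is out of reach on the arene into a conjugate addition. The C2 hydroxyl of 21 adds to a β-carbon of the 4-methoxycyclohexa-2,5-dienone to give 22, and acid then expels the angular methoxy group as its alcohol, so that ring A becomes aromatic with the former carbonyl as the C7 hydroxyl. The forward reaction must complete the cyclisation before acid is admitted.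

**21 ⇒ 20 ⇒ 19 ⇒ 18 ⇒ 17.** The angular C4a–OMe bond and two silyl groups are cut. A free C2 hydroxyl would attack the ipso carbon of the oxidised phenol and close a five-membered spiro ether, so the carbinol is silylated (18) before the ring A phenol is unmasked (19) and oxidised in the alcohol solvent (20). The ring A oxygen is singled out because it is the only aryl silyl ether, and an aryl–O–Si bond is cleaved far more easily than the alkyl–O–Si bond at C2.

**17 ⇒ 16 ⇒ 13 + 15 (from 14).** The C2–H bond and then the C2–aryl bond are cut. With C3 as the controlling centre, the Felkin–Anh model predicts opposite C2 configurations for aryl addition to an aldehyde and for hydride addition to the aryl ketone. Only hydride addition to 16 gives the carbinol that leads to the 2,3-trans chroman, so C2 is set by reduction. Ketone 16 comes from the N-methoxy-N-methylamide 13 and the aryllithium 15, which cannot over-add.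

**13 ⇒ 12 ⇒ 9 (through 10 and 11).** The C3–C4 bond is cut by a [3,3]-sigmatropic retron. One rearrangement of the allylic ester 9 sets C3, C4 and the E-alkene together, and the absolute configuration comes from the single carbinol centre of 9. The forward reaction needs the (E)-ketene acetal 10 and a chair transition state with the carbinol aryl group equatorial. The aryl group on the alkene terminus of 9 becomes ring A and the aryl group on the carbinol carbon becomes the styryl aryl, which is why the first carries the silyl ether and the second an allyl ether.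

**9 ⇒ 6 + 8; 6 ⇒ 5 ⇒ 4 ⇒ 2 + 3; 2 ⇐ 1; 8 ⇐ 7.** The ester C–O bond, the carbinol C–H bond (catalyst-controlled enone reduction) and the enone C=C bond (aldol condensation) are cut. Ring A comes from 3, the styryl aryl from 1, the benzyl group from 7 and the dimethoxyaryl group from 14, all simple para-oxygenated benzenes.

## Alternatives that were turned down

**Alternative 1:** The C2–aryl and C3–CH2 bonds are cut on an intact benzopyranone. In the forward sense a chiral rhodium catalyst adds an aryl zinc nucleophile 1,4 to 7-methoxy-4H-chromen-4-one A2, the enolate is held as a silyl enol ether, and a zinc-halide-promoted alkylation with a 4-silyloxybenzyl halide gives the 2,3-trans chromanone A1.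
- For: the ring A oxygen pattern is bought, C2 is set by a catalyst, the benzyl group enters anti to the C2 aryl group, and the 2,3-disubstituted core is reached in very few steps. On these points it is stronger than the chosen route.
- Against: the ortho-methoxy aryl nucleophile is a slow partner for this type of addition. More seriously, A1 still lacks C4. A styryl group would have to be added to a hindered, enolisable ketone that can also open by retro-oxa-Michael reaction, and the tertiary alcohol would then have to be removed reductively. The cation involved is delocalised over C4 and the styryl terminus, so hydride can enter at either end and from either face, under acid that also threatens C2–O1.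
- Comparison: the chosen route needs more steps and a dearomatisation, but it sets C3, C4 and the E-alkene in one pericyclic step and only has to form a C–O bond afterwards.

**Alternative 2:** The C2–C3 and C4–C4a bonds are cut in a formal [4+2] sense. An aryl oxocarbenium ion on the ring A oxygen is attacked by the benzyl-bearing terminus of the diene A4, and the styryl-stabilised allyl cation is captured by the ring A carbon para to the methoxy group, which gives the bis(silyl) ether A3 in one step.
- For: it is the most convergent plan, with two C–C bonds, the ring and all three stereocentres formed from simple components, and the stepwise cationic course favours the all-equatorial product. In step economy it is clearly stronger.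
- Against: nothing in the substrates controls the absolute configuration, and a chiral counter-anion able to control an acyclic aryl oxocarbenium ion in this annulation is not established. The electron-rich diene can polymerise or be attacked at the wrong terminus, the allyl cation can be captured at its distal end, and the Lewis acid can reopen the C2–O1 bond of the product.
- Comparison: the chosen route is longer, but its absolute configuration comes from a ketone reduction with a well-understood model and is passed on through a chair transition state.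

**Alternative 3:** The O1–C2 and C2–C3 bonds are cut. The phenol A6, which carries two identical styryl arms on a prochiral carbon, forms an aryl oxocarbenium ion with the dimethoxybenzaldehyde acetal. One enantiotopic arm attacks through its proximal carbon, and a trialkylsilane reduces the resulting benzylic cation to give A5, which is identical with 24.
- For: the benzyl and styryl groups come from one symmetric precursor, ring A needs no adjustment, and one step forms two bonds and three stereocentres through a chair with all groups equatorial. It is the shortest of all plans.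
- Against: the single enantiomer requires a chiral acid that distinguishes the two arms of an oxocarbenium Prins cyclisation terminated by hydride, which has not been shown for this substrate class. The silane can reduce the oxocarbenium ion before cyclisation, the benzylic cation can be trapped by the second arm, and the doubly allylic, benzylic C–H of A6 invites isomerisation.
- Comparison: the chosen route gives up this brevity and in return sets each stereocentre by an established, predictable event.

Key step: step 15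

## Route

**Step 1**
Reactants: 1 4'-hydroxyacetophenone
Product: 2 1-[4-(allyloxy)phenyl]ethan-1-one
Conditions: allyl bromide, K2CO3, acetone, reflux
Reagents that add atoms: allyl bromide (3-bromoprop-1-ene), C=CCBr
Why: Williamson ether synthesis on the phenoxide; the aryl allyl ether withstands all later bases, hydrides, organolithium reagents, the oxidant and the acid.

**Step 2**
Reactants: 2 1-[4-(allyloxy)phenyl]ethan-1-one; 3 4-hydroxybenzaldehyde
Product: 4 (2E)-1-[4-(allyloxy)phenyl]-3-(4-hydroxyphenyl)prop-2-en-1-one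
Conditions: HCl (4 M in 1,4-dioxane), EtOH, 0 °C to rt
Reagents that add atoms: none
Why: Acid-catalysed Claisen–Schmidt condensation (aldol addition of the enol, then dehydration to the conjugated E-enone); acid is used because hydroxide would turn the aldehyde into its unreactive phenoxide, and the allyl ether is inert to HCl at room temperature.

**Step 3**
Reactants: 4 (2E)-1-[4-(allyloxy)phenyl]-3-(4-hydroxyphenyl)prop-2-en-1-one
Product: 5 (2E)-1-[4-(allyloxy)phenyl]-3-{4-[(tert-butyldimethylsilyl)oxy]phenyl}prop-2-en-1-one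
Conditions: t-BuMe2SiCl, imidazole, DMF, rt
Reagents that add atoms: tert-butyl(chloro)dimethylsilane, CC(C)(C)[Si](C)(C)Cl
Why: Silylation of the phenol; the aryl silyl ether marks the future ring A oxygen and can later be cleaved beside an alkyl silyl ether and two allyl ethers.

**Step 4**
Reactants: 5 (2E)-1-[4-(allyloxy)phenyl]-3-{4-[(tert-butyldimethylsilyl)oxy]phenyl}prop-2-en-1-one
Product: 6 (1R,2E)-1-[4-(allyloxy)phenyl]-3-{4-[(tert-butyldimethylsilyl)oxy]phenyl}prop-2-en-1-ol
Conditions: (S)-1-methyl-3,3-diphenyltetrahydro-1H,3H-pyrrolo[1,2-c][1,3,2]oxazaborole (20 mol%), catecholborane, toluene, −78 °C; then MeOH, aq. NaHCO3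
Reagents that add atoms: none
Why: Corey–Bakshi–Shibata reduction: the ketone binds to the ring boron anti to its larger flank, taken to be the aryl group and not the trans-alkenyl group, and hydride is delivered from the coordinated borane, which should give the (R)-carbinol. Catecholborane at −78 °C reduces only the carbonyl group and does not hydroborate the allyl ether or the enone double bond.

**Step 5**
Reactants: 7 3-(4-hydroxyphenyl)propanoic acid
Product: 8 3-[4-(allyloxy)phenyl]propanoic acid
Conditions: allyl bromide, NaOH (2.5 equiv), EtOH/H2O, 70 °C; then aq. HCl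
Reagents that add atoms: allyl bromide (3-bromoprop-1-ene), C=CCBr
Why: Williamson etherification of the dianion; the phenoxide is much the better nucleophile in the protic medium, and any allyl ester formed is saponified by the excess hydroxide.

**Step 6**
Reactants: 6 (1R,2E)-1-[4-(allyloxy)phenyl]-3-{4-[(tert-butyldimethylsilyl)oxy]phenyl}prop-2-en-1-ol; 8 3-[4-(allyloxy)phenyl]propanoic acid
Product: 9 (1R,2E)-1-[4-(allyloxy)phenyl]-3-{4-[(tert-butyldimethylsilyl)oxy]phenyl}prop-2-en-1-yl 3-[4-(allyloxy)phenyl]propanoate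
Conditions: N,N'-dicyclohexylcarbodiimide, 4-(dimethylamino)pyridine (10 mol%), CH2Cl2, 0 °C; filtration through Et3N-deactivated silica
Reagents that add atoms: none
Why: Steglich esterification; acylation takes place at oxygen under neutral to basic conditions, so the C–O bond of the stereocentre is not broken and the configuration of 6 is kept. Acid is avoided because the diaryl-substituted allylic system ionises easily.

**Step 7**
Reactants: 9 (1R,2E)-1-[4-(allyloxy)phenyl]-3-{4-[(tert-butyldimethylsilyl)oxy]phenyl}prop-2-en-1-yl 3-[4-(allyloxy)phenyl]propanoate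
Product: 12 (2R,3R,4E)-2-[4-(allyloxy)benzyl]-5-[4-(allyloxy)phenyl]-3-{4-[(tert-butyldimethylsilyl)oxy]phenyl}pent-4-enoic acid, via (E)-silyl ketene acetal 10 (not isolated), via trimethylsilyl ester 11 (not isolated)
Conditions: LiN(iPr)2, Me3SiCl/Et3N, THF, −78 °C to rt (40 °C if needed); then H2O (citrate buffer)
Reagents that add atoms: none
Why: Ireland–Claisen rearrangement: kinetic enolisation in THF without a polar co-solvent gives the ketene acetal with the benzyl group cis to the allylic oxygen. The [3,3] shift through a chair with both aryl groups equatorial then delivers the anti acid and the E-alkene. The shift is suprafacial, so the (R)-carbinol centre of 9 is translated into the (2R,3R) centres of 12, the future C3 and C4.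

**Step 8**
Reactants: 12 (2R,3R,4E)-2-[4-(allyloxy)benzyl]-5-[4-(allyloxy)phenyl]-3-{4-[(tert-butyldimethylsilyl)oxy]phenyl}pent-4-enoic acid
Product: 13 (2R,3R,4E)-2-[4-(allyloxy)benzyl]-5-[4-(allyloxy)phenyl]-3-{4-[(tert-butyldimethylsilyl)oxy]phenyl}-N-methoxy-N-methylpent-4-enamide
Conditions: MeNH(OMe)·HCl, N-[3-(dimethylamino)propyl]-N'-ethylcarbodiimide hydrochloride, 1-hydroxybenzotriazole, iPr2NEt, CH2Cl2, 0 °C to rt
Reagents that add atoms: N,O-dimethylhydroxylamine hydrochloride, CNOC.Cl
Why: Carbodiimide amide coupling through the benzotriazolyl active ester; the α-stereocentre is not endangered because no ketene or azlactone pathway is open under these conditions.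

**Step 9**
Reactants: 13 (2R,3R,4E)-2-[4-(allyloxy)benzyl]-5-[4-(allyloxy)phenyl]-3-{4-[(tert-butyldimethylsilyl)oxy]phenyl}-N-methoxy-N-methylpent-4-enamide; 14 1-bromo-2,4-dimethoxybenzene
Product: 16 (2R,3R,4E)-2-[4-(allyloxy)benzyl]-5-[4-(allyloxy)phenyl]-3-{4-[(tert-butyldimethylsilyl)oxy]phenyl}-1-(2,4-dimethoxyphenyl)pent-4-en-1-one, via 2,4-dimethoxyphenyllithium 15 (not isolated)
Conditions: 14, n-butyllithium, THF, −78 °C; then 13, −78 to 0 °C; then H2O
Reagents that add atoms: none
Why: Bromine–lithium exchange followed by the Weinreb ketone synthesis; the chelated tetrahedral adduct does not collapse before the quench, so there is no second addition and the ketone with its α-stereocentre is never exposed to the aryllithium.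

**Step 10**
Reactants: 16 (2R,3R,4E)-2-[4-(allyloxy)benzyl]-5-[4-(allyloxy)phenyl]-3-{4-[(tert-butyldimethylsilyl)oxy]phenyl}-1-(2,4-dimethoxyphenyl)pent-4-en-1-one
Product: 17 (1R,2R,3R,4E)-2-[4-(allyloxy)benzyl]-5-[4-(allyloxy)phenyl]-3-{4-[(tert-butyldimethylsilyl)oxy]phenyl}-1-(2,4-dimethoxyphenyl)pent-4-en-1-ol
Conditions: LiAlH4, THF, −78 °C; then H2O, aq. NaOH
Reagents that add atoms: none
Why: Felkin–Anh controlled hydride addition: the branched carbon carrying the aryl and styryl groups is the large substituent and lies anti to the incoming hydride, which passes the α-hydrogen. This places the new hydroxyl anti to the benzyl group (1R), the relationship that becomes 2,3-trans in the chroman.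

**Step 11**
Reactants: 17 (1R,2R,3R,4E)-2-[4-(allyloxy)benzyl]-5-[4-(allyloxy)phenyl]-3-{4-[(tert-butyldimethylsilyl)oxy]phenyl}-1-(2,4-dimethoxyphenyl)pent-4-en-1-ol
Product: 18 (1R,2R,3R,4E)-2-[4-(allyloxy)benzyl]-5-[4-(allyloxy)phenyl]-3-{4-[(tert-butyldimethylsilyl)oxy]phenyl}-1-(2,4-dimethoxyphenyl)-1-[(triethylsilyl)oxy]pent-4-ene
Conditions: Et3SiCl, imidazole, 4-(dimethylamino)pyridine (cat.), DMF, rt
Reagents that add atoms: chlorotriethylsilane, CC[Si](Cl)(CC)CC
Why: Silylation of the secondary alcohol under basic conditions, which do not ionise the electron-rich benzylic carbinol; the silyl ether keeps this oxygen away from the ipso carbon during the phenol oxidation.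

**Step 12**
Reactants: 18 (1R,2R,3R,4E)-2-[4-(allyloxy)benzyl]-5-[4-(allyloxy)phenyl]-3-{4-[(tert-butyldimethylsilyl)oxy]phenyl}-1-(2,4-dimethoxyphenyl)-1-[(triethylsilyl)oxy]pent-4-ene
Product: 19 4-{(1E,3R,4R,5R)-4-[4-(allyloxy)benzyl]-1-[4-(allyloxy)phenyl]-5-(2,4-dimethoxyphenyl)-5-[(triethylsilyl)oxy]pent-1-en-3-yl}phenol
Conditions: K2CO3 (0.2 equiv), MeOH/THF, 0 °C to rt
Reagents that add atoms: none
Why: Base-catalysed methanolysis at silicon; phenoxide is a far better leaving group than a secondary alkoxide, so only the aryl silyl ether is cleaved and the alkyl triethylsilyl ether stays.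

**Step 13**
Reactants: 19 4-{(1E,3R,4R,5R)-4-[4-(allyloxy)benzyl]-1-[4-(allyloxy)phenyl]-5-(2,4-dimethoxyphenyl)-5-[(triethylsilyl)oxy]pent-1-en-3-yl}phenol
Product: 20 4-{(1E,3R,4R,5R)-4-[4-(allyloxy)benzyl]-1-[4-(allyloxy)phenyl]-5-(2,4-dimethoxyphenyl)-5-[(triethylsilyl)oxy]pent-1-en-3-yl}-4-methoxycyclohexa-2,5-dien-1-one
Conditions: PhI(OAc)2, MeOH, 0 °C
Reagents that add atoms: methanol, CO
Why: Oxidative dearomatisation of a para-alkylphenol with a trivalent iodine reagent: ligand exchange gives an aryloxyiodane, and the solvent attacks the para carbon as iodobenzene leaves. The only free phenol is that of ring A, the other arenes are ethers, and the silylated carbinol cannot intercept the ipso carbon.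

**Step 14**
Reactants: 20 4-{(1E,3R,4R,5R)-4-[4-(allyloxy)benzyl]-1-[4-(allyloxy)phenyl]-5-(2,4-dimethoxyphenyl)-5-[(triethylsilyl)oxy]pent-1-en-3-yl}-4-methoxycyclohexa-2,5-dien-1-one
Product: 21 4-{(1E,3R,4R,5R)-4-[4-(allyloxy)benzyl]-1-[4-(allyloxy)phenyl]-5-(2,4-dimethoxyphenyl)-5-hydroxypent-1-en-3-yl}-4-methoxycyclohexa-2,5-dien-1-one
Conditions: HF·pyridine, pyridine, THF, 0 °C
Reagents that add atoms: none
Why: Fluoride-mediated cleavage of the triethylsilyl ether in a pyridine-buffered medium, which is neither basic enough to start the conjugate addition uncontrolled nor acidic enough to ionise the methoxydienone or the benzylic carbinol.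

**Step 15**
Reactants: 21 4-{(1E,3R,4R,5R)-4-[4-(allyloxy)benzyl]-1-[4-(allyloxy)phenyl]-5-(2,4-dimethoxyphenyl)-5-hydroxypent-1-en-3-yl}-4-methoxycyclohexa-2,5-dien-1-one
Product: 23 (2R,3R,4R)-3-[4-(allyloxy)benzyl]-4-{(E)-2-[4-(allyloxy)phenyl]ethenyl}-2-(2,4-dimethoxyphenyl)-3,4-dihydro-2H-chromen-7-ol, via oxa-Michael adduct 22 (not isolated)
Conditions: 1,8-diazabicyclo[5.4.0]undec-7-ene (0.2 equiv), CH2Cl2, 0 °C to rt; then 4-methylbenzenesulfonic acid monohydrate (0.4 equiv), rt
Reagents that add atoms: none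
Why: The amidine base reversibly deprotonates the C2 carbinol, and the alkoxide adds in a 6-exo-trig oxa-Michael reaction to one β-carbon of the cross-conjugated dienone (the future C8a), which gives the 4a-methoxy-hexahydrochromen-7-one 22 through a chair-like transition state with the aryl, benzyl and styryl groups equatorial. The sulfonic acid then enolises the ketone towards C8, the now pentadienylic C4a–OMe bond ionises to the arenium ion of the product phenol, and loss of the C8a proton gives the aromatic ring with release of methanol. The closest known reaction type is the conjugate addition of tethered alcohols and amines to para-quinol ethers made by phenol oxidation, followed by acid-promoted rearomatisation. Only the six-membered ring can form, because the three-carbon tether C2–C3–C4 brings the oxygen to no other electrophilic carbon, and this places O1 ortho to C4a and leaves the former carbonyl as the C7 hydroxyl. The two β-carbons are diastereotopic, but both adducts and both ring-fusion configurations converge on one arene since C4a and C8a become sp2. No permanent stereocentre is formed, and C2, C3 and C4 take no part in the bond changes, so the all-trans (2R,3R,4R) arrangement of 21 is carried into 23. The step needs the cyclisation to be complete before acid is present, because uncyclised 21 would ionise at the dimethoxybenzylic carbinol or lose the C4 proton from the dienone; the base-then-acid order and the irreversible aromatisation secure this.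

**Step 16**
Reactants: 23 (2R,3R,4R)-3-[4-(allyloxy)benzyl]-4-{(E)-2-[4-(allyloxy)phenyl]ethenyl}-2-(2,4-dimethoxyphenyl)-3,4-dihydro-2H-chromen-7-ol
Product: 24 (2R,3R,4R)-3-[4-(allyloxy)benzyl]-4-{(E)-2-[4-(allyloxy)phenyl]ethenyl}-2-(2,4-dimethoxyphenyl)-7-methoxy-3,4-dihydro-2H-chromene
Conditions: MeI, K2CO3, acetone, 40 °C
Reagents that add atoms: iodomethane, CI
Why: Williamson methylation of the only free phenol; the other two phenolic oxygens are allyl ethers, so no selectivity is needed.

**Step 17**
Reactants: 24 (2R,3R,4R)-3-[4-(allyloxy)benzyl]-4-{(E)-2-[4-(allyloxy)phenyl]ethenyl}-2-(2,4-dimethoxyphenyl)-7-methoxy-3,4-dihydro-2H-chromene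
Product: 25 caraganin C, 4-{[(2R,3R,4R)-2-(2,4-dimethoxyphenyl)-4-[(E)-2-(4-hydroxyphenyl)ethenyl]-7-methoxy-3,4-dihydro-2H-chromen-3-yl]methyl}phenol
Conditions: Pd(PPh3)4 (5 mol%), morpholine, THF, rt
Reagents that add atoms: none
Why: Tsuji–Trost deallylation: zerovalent palladium inserts into each allyl–OAr bond, the phenoxide leaves, and morpholine captures the allyl group. The conditions are neutral and leave the methyl ethers, the styrene and the C2–O1 bond untouched.

## Compound list

1 | 4'-hydroxyacetophenone | CC(=O)c1ccc(O)cc1 | starting material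
2 | 1-[4-(allyloxy)phenyl]ethan-1-one | CC(=O)c1ccc(OCC=C)cc1 | intermediate
3 | 4-hydroxybenzaldehyde | O=Cc1ccc(O)cc1 | starting material
4 | (2E)-1-[4-(allyloxy)phenyl]-3-(4-hydroxyphenyl)prop-2-en-1-one | O=C(/C=C/c1ccc(O)cc1)c1ccc(OCC=C)cc1 | intermediate
5 | (2E)-1-[4-(allyloxy)phenyl]-3-{4-[(tert-butyldimethylsilyl)oxy]phenyl}prop-2-en-1-one | O=C(/C=C/c1ccc(O[Si](C)(C)C(C)(C)C)cc1)c1ccc(OCC=C)cc1 | intermediate
6 | (1R,2E)-1-[4-(allyloxy)phenyl]-3-{4-[(tert-butyldimethylsilyl)oxy]phenyl}prop-2-en-1-ol | O[C@@H](c1ccc(OCC=C)cc1)/C=C/c1ccc(O[Si](C)(C)C(C)(C)C)cc1 | intermediate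
7 | 3-(4-hydroxyphenyl)propanoic acid | OC(=O)CCc1ccc(O)cc1 | starting material
8 | 3-[4-(allyloxy)phenyl]propanoic acid | OC(=O)CCc1ccc(OCC=C)cc1 | intermediate
9 | (1R,2E)-1-[4-(allyloxy)phenyl]-3-{4-[(tert-butyldimethylsilyl)oxy]phenyl}prop-2-en-1-yl 3-[4-(allyloxy)phenyl]propanoate | O=C(CCc1ccc(OCC=C)cc1)O[C@@H](c1ccc(OCC=C)cc1)/C=C/c1ccc(O[Si](C)(C)C(C)(C)C)cc1 | intermediate
10 | (E)-trimethylsilyl ketene acetal of 9 (benzyl group cis to the allylic oxygen, trans to OSiMe3) | C[Si](C)(C)O/C(=C/Cc1ccc(OCC=C)cc1)O[C@@H](c1ccc(OCC=C)cc1)/C=C/c1ccc(O[Si](C)(C)C(C)(C)C)cc1 | intermediate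
11 | trimethylsilyl (2R,3R,4E)-2-[4-(allyloxy)benzyl]-5-[4-(allyloxy)phenyl]-3-{4-[(tert-butyldimethylsilyl)oxy]phenyl}pent-4-enoate | C[Si](C)(C)OC(=O)[C@H](Cc1ccc(OCC=C)cc1)[C@H](c1ccc(O[Si](C)(C)C(C)(C)C)cc1)/C=C/c1ccc(OCC=C)cc1 | intermediate
12 | (2R,3R,4E)-2-[4-(allyloxy)benzyl]-5-[4-(allyloxy)phenyl]-3-{4-[(tert-butyldimethylsilyl)oxy]phenyl}pent-4-enoic acid | OC(=O)[C@H](Cc1ccc(OCC=C)cc1)[C@H](c1ccc(O[Si](C)(C)C(C)(C)C)cc1)/C=C/c1ccc(OCC=C)cc1 | intermediate
13 | (2R,3R,4E)-2-[4-(allyloxy)benzyl]-5-[4-(allyloxy)phenyl]-3-{4-[(tert-butyldimethylsilyl)oxy]phenyl}-N-methoxy-N-methylpent-4-enamide | CON(C)C(=O)[C@H](Cc1ccc(OCC=C)cc1)[C@H](c1ccc(O[Si](C)(C)C(C)(C)C)cc1)/C=C/c1ccc(OCC=C)cc1 | intermediate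
14 | 1-bromo-2,4-dimethoxybenzene | COc1ccc(Br)c(OC)c1 | starting material
15 | 2,4-dimethoxyphenyllithium | [Li]c1ccc(OC)cc1OC | intermediate
16 | (2R,3R,4E)-2-[4-(allyloxy)benzyl]-5-[4-(allyloxy)phenyl]-3-{4-[(tert-butyldimethylsilyl)oxy]phenyl}-1-(2,4-dimethoxyphenyl)pent-4-en-1-one | O=C(c1ccc(OC)cc1OC)[C@H](Cc1ccc(OCC=C)cc1)[C@H](c1ccc(O[Si](C)(C)C(C)(C)C)cc1)/C=C/c1ccc(OCC=C)cc1 | intermediate
17 | (1R,2R,3R,4E)-2-[4-(allyloxy)benzyl]-5-[4-(allyloxy)phenyl]-3-{4-[(tert-butyldimethylsilyl)oxy]phenyl}-1-(2,4-dimethoxyphenyl)pent-4-en-1-ol | O[C@@H](c1ccc(OC)cc1OC)[C@H](Cc1ccc(OCC=C)cc1)[C@H](c1ccc(O[Si](C)(C)C(C)(C)C)cc1)/C=C/c1ccc(OCC=C)cc1 | intermediate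
18 | (1R,2R,3R,4E)-2-[4-(allyloxy)benzyl]-5-[4-(allyloxy)phenyl]-3-{4-[(tert-butyldimethylsilyl)oxy]phenyl}-1-(2,4-dimethoxyphenyl)-1-[(triethylsilyl)oxy]pent-4-ene | CC[Si](CC)(CC)O[C@@H](c1ccc(OC)cc1OC)[C@H](Cc1ccc(OCC=C)cc1)[C@H](c1ccc(O[Si](C)(C)C(C)(C)C)cc1)/C=C/c1ccc(OCC=C)cc1 | intermediate
19 | 4-{(1E,3R,4R,5R)-4-[4-(allyloxy)benzyl]-1-[4-(allyloxy)phenyl]-5-(2,4-dimethoxyphenyl)-5-[(triethylsilyl)oxy]pent-1-en-3-yl}phenol | CC[Si](CC)(CC)O[C@@H](c1ccc(OC)cc1OC)[C@H](Cc1ccc(OCC=C)cc1)[C@H](c1ccc(O)cc1)/C=C/c1ccc(OCC=C)cc1 | intermediate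
20 | 4-{(1E,3R,4R,5R)-4-[4-(allyloxy)benzyl]-1-[4-(allyloxy)phenyl]-5-(2,4-dimethoxyphenyl)-5-[(triethylsilyl)oxy]pent-1-en-3-yl}-4-methoxycyclohexa-2,5-dien-1-one | CC[Si](CC)(CC)O[C@@H](c1ccc(OC)cc1OC)[C@H](Cc1ccc(OCC=C)cc1)[C@H](C1(OC)C=CC(=O)C=C1)/C=C/c1ccc(OCC=C)cc1 | intermediate
21 | 4-{(1E,3R,4R,5R)-4-[4-(allyloxy)benzyl]-1-[4-(allyloxy)phenyl]-5-(2,4-dimethoxyphenyl)-5-hydroxypent-1-en-3-yl}-4-methoxycyclohexa-2,5-dien-1-one | O[C@@H](c1ccc(OC)cc1OC)[C@H](Cc1ccc(OCC=C)cc1)[C@H](C1(OC)C=CC(=O)C=C1)/C=C/c1ccc(OCC=C)cc1 | intermediate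
22 | (2R,3R,4R)-3-[4-(allyloxy)benzyl]-4-{(E)-2-[4-(allyloxy)phenyl]ethenyl}-2-(2,4-dimethoxyphenyl)-4a-methoxy-2,3,4,4a,8,8a-hexahydro-7H-chromen-7-one (C4a and C8a not defined, both forms converge) | COC12C=CC(=O)CC1O[C@@H](c1ccc(OC)cc1OC)[C@H](Cc1ccc(OCC=C)cc1)[C@H]2/C=C/c1ccc(OCC=C)cc1 | intermediate
23 | (2R,3R,4R)-3-[4-(allyloxy)benzyl]-4-{(E)-2-[4-(allyloxy)phenyl]ethenyl}-2-(2,4-dimethoxyphenyl)-3,4-dihydro-2H-chromen-7-ol | Oc1ccc2c(c1)O[C@@H](c1ccc(OC)cc1OC)[C@H](Cc1ccc(OCC=C)cc1)[C@H]2/C=C/c1ccc(OCC=C)cc1 | intermediate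
24 | (2R,3R,4R)-3-[4-(allyloxy)benzyl]-4-{(E)-2-[4-(allyloxy)phenyl]ethenyl}-2-(2,4-dimethoxyphenyl)-7-methoxy-3,4-dihydro-2H-chromene | COc1ccc2c(c1)O[C@@H](c1ccc(OC)cc1OC)[C@H](Cc1ccc(OCC=C)cc1)[C@H]2/C=C/c1ccc(OCC=C)cc1 | intermediate
25 | caraganin C | COc1ccc2c(c1)O[C@@H](c1ccc(OC)cc1OC)[C@H](Cc1ccc(O)cc1)[C@H]2/C=C/c1ccc(O)cc1 | target

## Step count and least certain steps

Total: 17 steps. Longest linear sequence: 16 steps (steps 1 to 4 and 6 to 17, from 1); step 5 is a one-step side branch.

**Step 15 (key step).** The conjugate addition is reversible, and under acid the β-alkoxy ketone can reopen. Ionisation at the dimethoxybenzylic C2, or loss of the C4 proton from the methoxydienone, can then outrun the loss of methanol. Long exposure to acid can also reopen C2–O1 in the product or protonate the electron-rich styrene.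
Fallback: the C8a–O1 bond is made by copper-catalysed intramolecular O-arylation instead. It sets out from 2 (with 8 and 14) and comes back at 24.
- Ketone 2 is condensed (NaOH, EtOH) with commercial 2-bromo-4-methoxybenzaldehyde to (2E)-1-[4-(allyloxy)phenyl]-3-(2-bromo-4-methoxyphenyl)prop-2-en-1-one F1.
- F1 is reduced as in step 4 to (1R,2E)-1-[4-(allyloxy)phenyl]-3-(2-bromo-4-methoxyphenyl)prop-2-en-1-ol F2, which is esterified with 8 to (1R,2E)-1-[4-(allyloxy)phenyl]-3-(2-bromo-4-methoxyphenyl)prop-2-en-1-yl 3-[4-(allyloxy)phenyl]propanoate F3.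
- Rearrangement as in step 7 gives (2R,3R,4E)-2-[4-(allyloxy)benzyl]-5-[4-(allyloxy)phenyl]-3-(2-bromo-4-methoxyphenyl)pent-4-enoic acid F4, and coupling as in step 8 gives (2R,3R,4E)-2-[4-(allyloxy)benzyl]-5-[4-(allyloxy)phenyl]-3-(2-bromo-4-methoxyphenyl)-N-methoxy-N-methylpent-4-enamide F5.
- An aryllithium would exchange with the aryl bromide, so F5 is treated with (2,4-dimethoxyphenyl)magnesium bromide F6 (from 14 and Mg) to give (2R,3R,4E)-2-[4-(allyloxy)benzyl]-5-[4-(allyloxy)phenyl]-3-(2-bromo-4-methoxyphenyl)-1-(2,4-dimethoxyphenyl)pent-4-en-1-one F7.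
- Reduction as in step 10 gives (1R,2R,3R,4E)-2-[4-(allyloxy)benzyl]-5-[4-(allyloxy)phenyl]-3-(2-bromo-4-methoxyphenyl)-1-(2,4-dimethoxyphenyl)pent-4-en-1-ol F8.
- CuI, 3,4,7,8-tetramethyl-1,10-phenanthroline and Cs2CO3 in toluene at 110 °C close the ring by Ullmann-type etherification and give 24, the 7-methoxy group being present from the start.

**Step 13.** The oxidised phenol may lose the doubly activated C4 proton (quinone methide formation, which erases C4) instead of capturing the solvent at the para carbon; attack at the ortho carbon is a lesser risk.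
Fallback: a dearomatisation that does not pass through a cationic phenol species. It sets out from 19 and comes back at 23.
- 19 is treated with KHSO5 (as 2KHSO5·KHSO4·K2SO4) and NaHCO3 in CH3CN/H2O (singlet-oxygen addition to the phenolate), then with Na2S2O3, to give the para-quinol 4-{(1E,3R,4R,5R)-4-[4-(allyloxy)benzyl]-1-[4-(allyloxy)phenyl]-5-(2,4-dimethoxyphenyl)-5-[(triethylsilyl)oxy]pent-1-en-3-yl}-4-hydroxycyclohexa-2,5-dien-1-one F9.
- Desilylation as in step 14 gives 4-{(1E,3R,4R,5R)-4-[4-(allyloxy)benzyl]-1-[4-(allyloxy)phenyl]-5-(2,4-dimethoxyphenyl)-5-hydroxypent-1-en-3-yl}-4-hydroxycyclohexa-2,5-dien-1-one F10.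
- The base of step 15 closes the ring to (2R,3R,4R)-3-[4-(allyloxy)benzyl]-4-{(E)-2-[4-(allyloxy)phenyl]ethenyl}-2-(2,4-dimethoxyphenyl)-4a-hydroxy-2,3,4,4a,8,8a-hexahydro-7H-chromen-7-one F11, and the acid removes water instead of methanol to give 23.

**Step 7.** The doubly aryl-stabilised allylic C–O bond of 9 may ionise before or during enolisation, which would exchange the two aryl termini and erode the enantiomeric purity. Imperfect ketene acetal geometry would lower the anti selectivity, and the amide base could also attack the carbinol C–H.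
Fallback: an Eschenmoser–Claisen rearrangement, which needs neither an isolated allylic ester nor a strong base. It sets out from 6 and 8 and comes back at 16.
- Acid 8 is converted (Me2NH, carbodiimide) into 3-[4-(allyloxy)phenyl]-N,N-dimethylpropanamide F12.
- O-Methylation (Me3OBF4) and then NaOMe give 3-[4-(allyloxy)phenyl]-1,1-dimethoxy-N,N-dimethylpropan-1-amine F13.
- Heating 6 with F13 in toluene, with removal of the alcohol formed, generates the ketene N,O-acetal with the benzyl group cis to the allylic oxygen. It rearranges through the same chair to (2R,3R,4E)-2-[4-(allyloxy)benzyl]-5-[4-(allyloxy)phenyl]-3-{4-[(tert-butyldimethylsilyl)oxy]phenyl}-N,N-dimethylpent-4-enamide F14.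
- Addition of 15 to F14 (stable tetrahedral adduct, ketone on work-up) gives 16.

**Step 10.** Facial selectivity may be poor, because the two carbon substituents of the controlling centre differ only moderately in size and the ketone is hindered.
Fallback: kinetic selectivity is given up in favour of separation and recycling. It sets out from 16 and returns to 16. The unwanted epimer (1S,2R,3R,4E)-2-[4-(allyloxy)benzyl]-5-[4-(allyloxy)phenyl]-3-{4-[(tert-butyldimethylsilyl)oxy]phenyl}-1-(2,4-dimethoxyphenyl)pent-4-en-1-ol F15 is separated from 17 by chromatography, oxidised back to 16 with Dess–Martin periodinane and reduced again. Inversion by substitution is not an option, because this benzylic centre would ionise.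

**Step 4.** Enantiofacial discrimination between an aryl and a trans-alkenyl flank may be incomplete, and its sense has to be confirmed (antipodal catalyst if needed). The electron-rich allylic alcohol can also lose configurational purity by ionisation on acidic surfaces.
Fallback: the carbinol centre is set by enantioselective 1,2-addition of an aryl group instead of by reduction. It sets out from 3 and comes back at 6.
- 3 is silylated (as in step 3) to 4-[(tert-butyldimethylsilyl)oxy]benzaldehyde F16.
- A Wittig reaction with (triphenylphosphoranylidene)acetaldehyde gives (2E)-3-{4-[(tert-butyldimethylsilyl)oxy]phenyl}prop-2-enal F17.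
- Catalytic asymmetric aryl transfer from commercial [4-(allyloxy)phenyl]boronic acid and ZnEt2, in the presence of a chiral β-amino alcohol ligand, gives 6.

## Further compounds

F1 | step 15 | (2E)-1-[4-(allyloxy)phenyl]-3-(2-bromo-4-methoxyphenyl)prop-2-en-1-one | O=C(/C=C/c1ccc(OC)cc1Br)c1ccc(OCC=C)cc1
F2 | step 15 | (1R,2E)-1-[4-(allyloxy)phenyl]-3-(2-bromo-4-methoxyphenyl)prop-2-en-1-ol | O[C@@H](c1ccc(OCC=C)cc1)/C=C/c1ccc(OC)cc1Br
F3 | step 15 | (1R,2E)-1-[4-(allyloxy)phenyl]-3-(2-bromo-4-methoxyphenyl)prop-2-en-1-yl 3-[4-(allyloxy)phenyl]propanoate | O=C(CCc1ccc(OCC=C)cc1)O[C@@H](c1ccc(OCC=C)cc1)/C=C/c1ccc(OC)cc1Br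
F4 | step 15 | (2R,3R,4E)-2-[4-(allyloxy)benzyl]-5-[4-(allyloxy)phenyl]-3-(2-bromo-4-methoxyphenyl)pent-4-enoic acid | OC(=O)[C@H](Cc1ccc(OCC=C)cc1)[C@H](c1ccc(OC)cc1Br)/C=C/c1ccc(OCC=C)cc1
F5 | step 15 | (2R,3R,4E)-2-[4-(allyloxy)benzyl]-5-[4-(allyloxy)phenyl]-3-(2-bromo-4-methoxyphenyl)-N-methoxy-N-methylpent-4-enamide | CON(C)C(=O)[C@H](Cc1ccc(OCC=C)cc1)[C@H](c1ccc(OC)cc1Br)/C=C/c1ccc(OCC=C)cc1
F6 | step 15 | (2,4-dimethoxyphenyl)magnesium bromide | COc1ccc([Mg]Br)c(OC)c1
F7 | step 15 | (2R,3R,4E)-2-[4-(allyloxy)benzyl]-5-[4-(allyloxy)phenyl]-3-(2-bromo-4-methoxyphenyl)-1-(2,4-dimethoxyphenyl)pent-4-en-1-one | O=C(c1ccc(OC)cc1OC)[C@H](Cc1ccc(OCC=C)cc1)[C@H](c1ccc(OC)cc1Br)/C=C/c1ccc(OCC=C)cc1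
F8 | step 15 | (1R,2R,3R,4E)-2-[4-(allyloxy)benzyl]-5-[4-(allyloxy)phenyl]-3-(2-bromo-4-methoxyphenyl)-1-(2,4-dimethoxyphenyl)pent-4-en-1-ol | O[C@@H](c1ccc(OC)cc1OC)[C@H](Cc1ccc(OCC=C)cc1)[C@H](c1ccc(OC)cc1Br)/C=C/c1ccc(OCC=C)cc1
F9 | step 13 | 4-{(1E,3R,4R,5R)-4-[4-(allyloxy)benzyl]-1-[4-(allyloxy)phenyl]-5-(2,4-dimethoxyphenyl)-5-[(triethylsilyl)oxy]pent-1-en-3-yl}-4-hydroxycyclohexa-2,5-dien-1-one | CC[Si](CC)(CC)O[C@@H](c1ccc(OC)cc1OC)[C@H](Cc1ccc(OCC=C)cc1)[C@H](C1(O)C=CC(=O)C=C1)/C=C/c1ccc(OCC=C)cc1
F10 | step 13 | 4-{(1E,3R,4R,5R)-4-[4-(allyloxy)benzyl]-1-[4-(allyloxy)phenyl]-5-(2,4-dimethoxyphenyl)-5-hydroxypent-1-en-3-yl}-4-hydroxycyclohexa-2,5-dien-1-one | O[C@@H](c1ccc(OC)cc1OC)[C@H](Cc1ccc(OCC=C)cc1)[C@H](C1(O)C=CC(=O)C=C1)/C=C/c1ccc(OCC=C)cc1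
F11 | step 13 | (2R,3R,4R)-3-[4-(allyloxy)benzyl]-4-{(E)-2-[4-(allyloxy)phenyl]ethenyl}-2-(2,4-dimethoxyphenyl)-4a-hydroxy-2,3,4,4a,8,8a-hexahydro-7H-chromen-7-one | OC12C=CC(=O)CC1O[C@@H](c1ccc(OC)cc1OC)[C@H](Cc1ccc(OCC=C)cc1)[C@H]2/C=C/c1ccc(OCC=C)cc1
F12 | step 7 | 3-[4-(allyloxy)phenyl]-N,N-dimethylpropanamide | CN(C)C(=O)CCc1ccc(OCC=C)cc1
F13 | step 7 | 3-[4-(allyloxy)phenyl]-1,1-dimethoxy-N,N-dimethylpropan-1-amine | CN(C)C(OC)(OC)CCc1ccc(OCC=C)cc1
F14 | step 7 | (2R,3R,4E)-2-[4-(allyloxy)benzyl]-5-[4-(allyloxy)phenyl]-3-{4-[(tert-butyldimethylsilyl)oxy]phenyl}-N,N-dimethylpent-4-enamide | CN(C)C(=O)[C@H](Cc1ccc(OCC=C)cc1)[C@H](c1ccc(O[Si](C)(C)C(C)(C)C)cc1)/C=C/c1ccc(OCC=C)cc1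
F15 | step 10 | (1S,2R,3R,4E)-2-[4-(allyloxy)benzyl]-5-[4-(allyloxy)phenyl]-3-{4-[(tert-butyldimethylsilyl)oxy]phenyl}-1-(2,4-dimethoxyphenyl)pent-4-en-1-ol | O[C@H](c1ccc(OC)cc1OC)[C@H](Cc1ccc(OCC=C)cc1)[C@H](c1ccc(O[Si](C)(C)C(C)(C)C)cc1)/C=C/c1ccc(OCC=C)cc1
F16 | step 4 | 4-[(tert-butyldimethylsilyl)oxy]benzaldehyde | CC(C)(C)[Si](C)(C)Oc1ccc(C=O)cc1
F17 | step 4 | (2E)-3-{4-[(tert-butyldimethylsilyl)oxy]phenyl}prop-2-enal | CC(C)(C)[Si](C)(C)Oc1ccc(/C=C/C=O)cc1
A1 | alternative 1 | (2R,3S)-2-(2,4-dimethoxyphenyl)-7-methoxy-3-{4-[(triisopropylsilyl)oxy]benzyl}chroman-4-one (2,3-trans) | COc1ccc2c(c1)O[C@@H](c1ccc(OC)cc1OC)[C@H](Cc1ccc(O[Si](C(C)C)(C(C)C)C(C)C)cc1)C2=O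
A2 | alternative 1 | 7-methoxy-4H-chromen-4-one | COc1ccc2c(c1)occc2=O
A3 | alternative 2 | bis(triisopropylsilyl) ether of caraganin C | COc1ccc2c(c1)O[C@@H](c1ccc(OC)cc1OC)[C@H](Cc1ccc(O[Si](C(C)C)(C(C)C)C(C)C)cc1)[C@H]2/C=C/c1ccc(O[Si](C(C)C)(C(C)C)C(C)C)cc1
A4 | alternative 2 | (1E,3E)-1,5-bis{4-[(triisopropylsilyl)oxy]phenyl}penta-1,3-diene | CC(C)[Si](Oc1ccc(C/C=C/C=C/c2ccc(O[Si](C(C)C)(C(C)C)C(C)C)cc2)cc1)(C(C)C)C(C)C
A5 | alternative 3 | bis(allyl) ether of caraganin C | COc1ccc2c(c1)O[C@@H](c1ccc(OC)cc1OC)[C@H](Cc1ccc(OCC=C)cc1)[C@H]2/C=C/c1ccc(OCC=C)cc1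
A6 | alternative 3 | 2-{(1E,4E)-1,5-bis[4-(allyloxy)phenyl]penta-1,4-dien-3-yl}-5-methoxyphenol | COc1ccc(C(/C=C/c2ccc(OCC=C)cc2)/C=C/c2ccc(OCC=C)cc2)c(O)c1
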